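Start from the early times: at 0.500 min the summer run shows 0.3 % target, while at 0.333 min the spring run already shows more, 5.6 %. Now look at the end of the spring run, where the last 2.50 min added 5.7 percentage points and 25.5 % stands. Decide what to charge next.

| setting | summer | spring | Friday's | Tuesday's | Saturday's | Sunday's | Wednesday's |
|---|---|---|---|---|---|---|---|
| starting material | 0.52 M | 0.52 M | 0.52 M | 0.52 M | 0.52 M | 0.52 M | 0.52 M |
| reagent | 0.312 M | 0.312 M | 0.312 M | 0.312 M | 0.312 M | 0.312 M | 0.312 M |
| free catalyst | 32 mM | 500 mM | 25 mM | 50 mM | 100 mM | 200 mM | 400 mM |
| remark | run made earlier | run made earlier |  |  |  |  |  |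
| time |  |  | 4.0 min | 4.0 min | 4.0 min | 4.0 min | 4.0 min |

| summer: time / min | summer: target / % | spring: time / min | spring: target / % |
|---|---|---|---|
| 0.500 | 0.3 | 0.333 | 5.6 |
| 1.33 | 7.7 | 0.667 | 14.1 |
| 2.50 | 13.1 | 1.50 | 19.8 |
| 4.00 | 18.7 | 4.00 | 25.5 |

(scatter of a reading: 1 percentage point)

- amount of target at the end, in percent of the starting material charged for Friday's, Tuesday's, Saturday's, Sunday's, Wednesday's, in this order
- how the row runs (rises all the way / falls all the way / falls, then rises / rises, then falls / hardly changes)

- "hardly changes" means that all values lie within two and a half points (for a concentration: within two and a half percent of the largest)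

Count everything as a fraction of the starting material charge. The reagent, the limiting reagent here, is charged at 60.0 %. My assumption: each target takes one reagent, and reagent consumed without showing as target sits on the catalyst in a bound form that can release target and take it back. Suppose the spring reagent is consumed at the last reading. Then 34.5 % is bound, and of a catalyst charge of 96.2 %, 61.7 % is free. Multiply target by free catalyst and divide by bound catalyst: that is the hold-back number, a dissociation constant, here 0.456. It is a reading, and it carries the scatter of one spring point.

Use it on the other charges, with starting material and reagent as charged in the row. Guess a target, work out bound and free, let the number return a target, take the midpoint and go round again. Read the result as my ceiling for that charge, not as a yield. Wednesday's comes to 29.7 %, Sunday's to more, 41.6 %. The summer run reached 18.7 %, under its ceiling of 56.6 %, and its last 1.50 min still added 5.6 points. So charge Sunday's amount for yield, and keep Wednesday's as the test, where I commit to a figure near its ceiling.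

The forecast gives 17 %, 22 %, 26 %, 28 %, 26.5 %, so rises, then falls, on the grounds that “At high catalyst, the plateau is lowered”. Its highest figure stands at Sunday's too, but its Wednesday's figure is lower than my ceiling.

The flasks give 15.3 %, 25.5 %, 36.2 %, 38.2 %, 28.1 %: rises, then falls.

    reagent + free catalyst → catalyst intermediate A (k = 9.70 L mol⁻¹ min⁻¹)
    starting material + catalyst intermediate A → catalyst intermediate B (k = 7.00 L mol⁻¹ min⁻¹)
    catalyst intermediate B ⇌ free catalyst + target (K = 0.210 M, k = 3.30 min⁻¹)
    2 starting material → self-condensation product (k = 0.0970 L mol⁻¹ min⁻¹)

Wednesday's ended with 0.0127 % of its reagent charge left and 31.4 % of the starting material charge as catalyst intermediate B, beside its target. Its ceiling stands 1.6 points above that target. Put the hold-back number on Saturday's: the ceiling comes to 49.9 %. At 40.0 min, with 0 % of its reagent left, Saturday's holds 49.4 % target.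

All runs were generated by integration on assumed constants; scatter was added.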